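Start from the capture agent.

common to all: starting complex 0.050 M
- ash: incoming ligand 2 equiv; leaving ligand 1 equiv; capture agent 0.015 M; run made earlier
- flask: incoming ligand 2.00 equiv; leaving ligand 0.500 equiv; capture agent 0.0150 M; time 25 h

ash run (percent of the starting complex charged)

| time / h | complex with two exchanged / % | trapped intermediate / % | complex with three exchanged / % | complex with one exchanged / % | side product / % | starting complex / % |
|---|---|---|---|---|---|---|
| 0.417 | 0.4 | 1.0 | 0.5 | 5.4 | 0 | 91.9 |
| 0.833 | 0.2 | 4.9 | 0.3 | 9.2 | 1.0 | 85.2 |
| 1.33 | 1.9 | 9.2 | 0 | 11.0 | 1.3 | 78.3 |
| 2.50 | 0.6 | 17.1 | 0 | 12.7 | 4.5 | 64.7 |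
| 5.00 | 1.3 | 25.6 | 0.5 | 15.1 | 12.5 | 45.8 |

(scatter of a reading: 0.5 percentage points)

- what was read earlier has a scatter of 0.5 percentage points, one standard deviation
- no earlier run changes the charge of leaving ligand; that part of a forecast is a guess

1. the species in which most of what was charged as starting complex, at 25 h sits (complex with one exchanged / complex with two exchanged / starting complex / trapped intermediate / side product / complex with three exchanged)
2. the largest share itself, whichever of these holds it, in percent of the starting complex charged

I take it that each trapped intermediate uses up one capture agent, and with 0.0150 M of it against 0.050 M of starting complex I treat that agent as the limiting reagent of the trapping. This gives 30.0%, the capture ceiling: capture agent charged over starting complex charged, the share that trapping can hold. The ash run has the same ceiling and differs from this flask in leaving ligand and in length, so I draw this flask's curve from the ash run and leave the leaving ligand aside as a guess.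

In the ash run the trapped intermediate stands at 9.2% by 1.33 h, then gains 8.5 percentage points from 2.50 h to 5.00 h. With 4.4 points of room left at the last reading, that pace puts the knee of this flask's curve, as I draw it, at 6.29 h.

Over the same stretch of the ash run the side product gains 8 points, while starting complex and complex with one exchanged together average 69.2%. I read that as a drain of 0.0463 h⁻¹. At the knee I put the side product near 16.6%, and past the knee I let that drain carry on unchanged. On this reckoning the side product crosses the ceiling near 12.5 h and heads for a level of 70.0%. At 25 h my reckoning leaves 22.5% unconverted and gives 47.5% side product.

The forecast says side product at 52%, above my figure, on the grounds that “all later flux goes to side product”.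

This flask puts 51.6% in side product, more than the 30.0% of trapped intermediate, which stands at the ceiling with 0.0053% of the capture agent left.

    complex with one exchanged + capture agent → trapped intermediate (k = 66.0 M⁻¹ h⁻¹)
    complex with one exchanged + incoming ligand ⇌ leaving ligand + complex with two exchanged (K = 0.110, k = 3.80 M⁻¹ h⁻¹)
    complex with two exchanged + incoming ligand ⇌ leaving ligand + complex with three exchanged (K = 0.100, k = 1.30 M⁻¹ h⁻¹)
    starting complex + incoming ligand ⇌ leaving ligand + complex with one exchanged (K = 0.480, k = 2.20 M⁻¹ h⁻¹)
    leaving ligand → by-product carried off (k = 0.430 h⁻¹)
    complex with two exchanged → side product (k = 4.20 h⁻¹)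

A neighbouring flask charged with 0.20 M of starting complex and still 0.0150 M of capture agent has a ceiling of 7.50%. That neighbouring flask ends with 7.50% of trapped intermediate and 84.8% of side product.

The readings are calculated for substances that don't exist; noise was put on by code.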